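## Retrosynthetic overview

1. Target 17 ⇐ hydroxyl-directed epoxidation of allylic alcohol 16 (ring-fused oxirane, made last) ⇐ 1,2-reduction of α'-acyloxy enone 15.
2. Key disconnection, the C1–O bond: 15 ⇐ enone 11 + bis[(2R)-2-methylbutanoyl] peroxide 14, a cis-selective α'-acyloxylation that sets C1 and brings in the whole ester.
3. 11 ⇐ asymmetric epoxidation of the prenyl alkene (side-chain oxirane, made first) ⇐ angelate 10 ⇐ alcohol 8 + angelic acid 9.
4. 8 ⇐ cross-metathesis of 6 ⇐ enantioselective allylboration of enal 3 ⇐ allylic oxidation of (R)-carvone 1.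
5. Ring order: the cyclohexane comes intact from carvone (C6 stereocentre), then the side-chain oxirane (step 5), then the ring-fused oxirane (step 9).

Locants used below: C1 = ring CH bearing the 2-methylbutanoate, C2 = ring carbinol, C3/C4 = ring oxirane, C6 = ring CH bearing the side chain, C7(=C14H2), C8 = angelate carbinol, C10/C11 = side-chain oxirane.

Assumption: the ring ester is the (2R)-2-methylbutanoate exactly as drawn, and (R)-2-methylbutanoic acid, angelic acid and (R)-carvone are bought as such.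

## Route

Step 1
Reactants: 1 (R)-(−)-carvone
Product: 3 2-[(1R)-4-methyl-5-oxocyclohex-3-en-1-yl]prop-2-enal, via allylic alcohol 2 (not isolated)
Conditions: SeO2 (20 mol%), t-BuOOH (2.5 equiv), CH2Cl2, rt; filter; then MnO2 (10 equiv), CH2Cl2, rt
Reagents that add atoms: tert-butyl hydroperoxide, CC(C)(C)OO (oxygen relayed through SeO2)
Why: SeO2-catalysed allylic oxidation (ene reaction then [2,3]-sigmatropic shift, reoxidised by t-BuOOH) attacks the only electron-rich alkene and hydroxylates its methyl group, and MnO2 then oxidises the primary allylic alcohol 2 to the enal without touching the C6 stereocentre.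

Step 2
Reactants: 3 2-[(1R)-4-methyl-5-oxocyclohex-3-en-1-yl]prop-2-enal; 4 allylboronic acid pinacol ester
Product: 6 (5R)-5-[(3S)-3-hydroxyhexa-1,5-dien-2-yl]-2-methylcyclohex-2-en-1-one, via borate ester 5 (not isolated)
Conditions: (S)-TRIP [(S)-3,3'-bis(2,4,6-triisopropylphenyl)-1,1'-binaphthyl-2,2'-diyl hydrogen phosphate] (5 mol%), 4 Å MS, toluene, −30 °C; aq. NaHCO3 work-up
Reagents that add atoms: allylboronic acid pinacol ester 4, C=CCB1OC(C)(C)C(C)(C)O1
Why: Chiral phosphoric acid-catalysed allylboration through a closed chair transition state reacts only with the aldehyde (the enone carbonyl is inert), and the (S)-catalyst directs Si-face attack to set C8 as S.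

Step 3
Reactants: 6 (5R)-5-[(3S)-3-hydroxyhexa-1,5-dien-2-yl]-2-methylcyclohex-2-en-1-one; 7 2-methylbut-2-ene
Product: 8 (5R)-5-[(3S)-3-hydroxy-6-methylhepta-1,5-dien-2-yl]-2-methylcyclohex-2-en-1-one
Conditions: second-generation Grubbs catalyst RuCl2(=CHPh)(PCy3)(H2IMes) (3 mol%), 2-methylbut-2-ene/CH2Cl2 1:1, 40 °C, sealed tube
Reagents that add atoms: 2-methylbut-2-ene 7, CC=C(C)C
Why: Olefin cross-metathesis engages only the monosubstituted alkene, and excess 2-methylbut-2-ene funnels it to the metathesis-inert trisubstituted prenyl alkene; no stereocentre is touched.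

Step 4
Reactants: 8 (5R)-5-[(3S)-3-hydroxy-6-methylhepta-1,5-dien-2-yl]-2-methylcyclohex-2-en-1-one; 9 angelic acid [(2Z)-2-methylbut-2-enoic acid]
Product: 10 (3S)-6-methyl-2-[(1R)-4-methyl-5-oxocyclohex-3-en-1-yl]hepta-1,5-dien-3-yl (2Z)-2-methylbut-2-enoate
Conditions: 9, 2,4,6-trichlorobenzoyl chloride, Et3N, toluene, rt, 2 h; then 8, 80 °C (no DMAP)
Reagents that add atoms: angelic acid 9, C/C=C(/C)C(=O)O
Why: Yamaguchi esterification via the mixed anhydride without a nucleophilic catalyst acylates the hindered alcohol with retention at C8 (only the O–acyl bond is formed) and avoids the angelate-to-tiglate isomerisation seen with DMAP-type activation.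

Step 5
Reactants: 10 (3S)-6-methyl-2-[(1R)-4-methyl-5-oxocyclohex-3-en-1-yl]hepta-1,5-dien-3-yl (2Z)-2-methylbut-2-enoate
Product: 11 (2S)-1-[(2R)-3,3-dimethyloxiran-2-yl]-3-[(1R)-4-methyl-5-oxocyclohex-3-en-1-yl]but-3-en-2-yl (2Z)-2-methylbut-2-enoate
Conditions: D-fructose-derived Shi ketone (30 mol%), Oxone (2KHSO5·KHSO4·K2SO4), K2CO3, Bu4NHSO4 (cat.), MeCN/CH2(OMe)2/aq. Na2B4O7–Na2EDTA buffer (pH 10.5), 0 °C, 2 h
Reagents that add atoms: potassium peroxymonosulfate (active part of Oxone), [K+].[O-]S(=O)(=O)OO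
Why: Shi asymmetric epoxidation via the chiral dioxirane (spiro transition state) picks the electron-rich trisubstituted prenyl alkene over the enone, the enoate and the hindered 1,1-disubstituted alkene, and the D-fructose-derived ketone delivers oxygen to the face that gives 10R.

Step 6
Reactants: 12 (2R)-2-methylbutanoic acid (2 equiv; two molecules are joined through the peroxide O–O unit)
Product: 14 bis[(2R)-2-methylbutanoyl] peroxide, via peroxy acid 13 (not isolated)
Conditions: 12 (2.0 equiv), N,N'-dicyclohexylcarbodiimide (2.0 equiv), H2O2 (1.0 equiv, ethereal), CH2Cl2/Et2O, −15 → 0 °C; cold filtration; kept as a titrated solution below 0 °C, never concentrated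
Reagents that add atoms: hydrogen peroxide, OO; (2R)-2-methylbutanoic acid 12 (second molecule, which acylates peroxy acid 13), CC[C@@H](C)C(=O)O
Why: Carbodiimide-mediated double acylation of H2O2 (the O-acylisourea of the first molecule of 12 gives peroxy acid 13, which is acylated by the O-acylisourea of the second molecule of 12) under neutral conditions gives the symmetrical diacyl peroxide without enolising the α-stereocentres.

Step 7
Reactants: 11 (2S)-1-[(2R)-3,3-dimethyloxiran-2-yl]-3-[(1R)-4-methyl-5-oxocyclohex-3-en-1-yl]but-3-en-2-yl (2Z)-2-methylbut-2-enoate; 14 bis[(2R)-2-methylbutanoyl] peroxide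
Product: 15 (1R,6S)-6-[(3S)-4-[(2R)-3,3-dimethyloxiran-2-yl]-3-{[(2Z)-2-methylbut-2-enoyl]oxy}but-1-en-2-yl]-3-methyl-2-oxocyclohex-3-en-1-yl (2R)-2-methylbutanoate
Conditions: 9-amino(9-deoxy)epi-quinidine (20 mol%; the pseudoenantiomer that delivers oxygen to the 1R face, checked against its quinine-derived counterpart in a first run), 12 (20 mol%), BHT (10 mol%), 4 Å MS, THF, −10 → 0 °C, dark; cold silica filtration, used at once
Reagents that add atoms: bis[(2R)-2-methylbutanoyl] peroxide 14, CC[C@@H](C)C(=O)OOC(=O)[C@H](C)CC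
Why: Proposed new method: a cinchona primary amine condenses with the enone (carboxylic acid co-catalyst) to an iminium ion that tautomerises to the cross-conjugated 2-amino-1,3-diene, the protonated quinuclidine hydrogen-bonds a peroxide carbonyl and steers attack of C1 on the O–O bond (carboxylate of 12 leaves) to the C1 face syn to the C6 side chain, and hydrolysis releases 15 and the amine, so that catalyst control overrides the modest anti bias of the C6 substituent and gives the kinetic cis (1R) product with the intact (2R)-acyl group; the closest known reaction type is the cinchona primary amine-catalysed enantioselective α-benzoyloxylation of cyclic ketones with dibenzoyl peroxide, and new here are the aliphatic α-branched diacyl peroxide, reaction at the α'-carbon of an α-methyl enone and the reagent-controlled cis diastereoselection.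

Step 8
Reactants: 15 (1R,6S)-6-[(3S)-4-[(2R)-3,3-dimethyloxiran-2-yl]-3-{[(2Z)-2-methylbut-2-enoyl]oxy}but-1-en-2-yl]-3-methyl-2-oxocyclohex-3-en-1-yl (2R)-2-methylbutanoate
Product: 16 (1R,2S,6S)-6-[(3S)-4-[(2R)-3,3-dimethyloxiran-2-yl]-3-{[(2Z)-2-methylbut-2-enoyl]oxy}but-1-en-2-yl]-2-hydroxy-3-methylcyclohex-3-en-1-yl (2R)-2-methylbutanoate
Conditions: NaBH4, CeCl3·7H2O, MeOH, −78 °C, 15 min; AcOH quench at −78 °C
Reagents that add atoms: none
Why: Luche 1,2-reduction: hydride adds along the axial trajectory anti to the axial C1 acyloxy group (polar Felkin–Anh, the same face that turns carvone into cis-carveol), so the new C2–OH is cis to both the C1 ester and the C6 side chain, while −78 °C and an acidic quench prevent C1 epimerisation and 1,2-acyl migration.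

Step 9
Reactants: 16 (1R,2S,6S)-6-[(3S)-4-[(2R)-3,3-dimethyloxiran-2-yl]-3-{[(2Z)-2-methylbut-2-enoyl]oxy}but-1-en-2-yl]-2-hydroxy-3-methylcyclohex-3-en-1-yl (2R)-2-methylbutanoate
Product: 17 (1R,2R,3R,4S,6S)-4-[(3S)-4-[(2R)-3,3-dimethyloxiran-2-yl]-3-{[(2Z)-2-methylbut-2-enoyl]oxy}but-1-en-2-yl]-2-hydroxy-1-methyl-7-oxabicyclo[4.1.0]heptan-3-yl (2R)-2-methylbutanoate (target CNP0181486.1)
Conditions: VO(acac)2 (5 mol%), t-BuOOH (1.5 equiv, in decane), CH2Cl2, 0 °C → rt
Reagents that add atoms: tert-butyl hydroperoxide, CC(C)(C)OO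
Why: Vanadium-catalysed hydroxyl-directed epoxidation delivers the peroxide oxygen within a pentavalent vanadium alkoxide–peroxide complex to the alkene face syn to the C2–OH, setting C3 and C4 with the oxirane cis to OH, ester and side chain, and leaves the non-allylic 7(14)-alkene, the enoate and the existing oxirane alone.

## Compound list

1 | (R)-(−)-carvone, (5R)-2-methyl-5-(prop-1-en-2-yl)cyclohex-2-en-1-one | C=C(C)[C@@H]1CC=C(C)C(=O)C1 | starting material
2 | (5R)-5-(3-hydroxyprop-1-en-2-yl)-2-methylcyclohex-2-en-1-one | C=C(CO)[C@@H]1CC=C(C)C(=O)C1 | intermediate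
3 | 2-[(1R)-4-methyl-5-oxocyclohex-3-en-1-yl]prop-2-enal | C=C(C=O)[C@@H]1CC=C(C)C(=O)C1 | intermediate
4 | allylboronic acid pinacol ester, 2-allyl-4,4,5,5-tetramethyl-1,3,2-dioxaborolane | C=CCB1OC(C)(C)C(C)(C)O1 | starting material
5 | pinacol borate ester of 6, 2-{[(3S)-2-[(1R)-4-methyl-5-oxocyclohex-3-en-1-yl]hexa-1,5-dien-3-yl]oxy}-4,4,5,5-tetramethyl-1,3,2-dioxaborolane | C=C([C@H](CC=C)OB1OC(C)(C)C(C)(C)O1)[C@@H]1CC=C(C)C(=O)C1 | intermediate
6 | (5R)-5-[(3S)-3-hydroxyhexa-1,5-dien-2-yl]-2-methylcyclohex-2-en-1-one | C=C([C@H](CC=C)O)[C@@H]1CC=C(C)C(=O)C1 | intermediate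
7 | 2-methylbut-2-ene | CC=C(C)C | starting material
8 | (5R)-5-[(3S)-3-hydroxy-6-methylhepta-1,5-dien-2-yl]-2-methylcyclohex-2-en-1-one | C=C([C@H](CC=C(C)C)O)[C@@H]1CC=C(C)C(=O)C1 | intermediate
9 | angelic acid, (2Z)-2-methylbut-2-enoic acid | C/C=C(/C)C(=O)O | starting material
10 | (3S)-6-methyl-2-[(1R)-4-methyl-5-oxocyclohex-3-en-1-yl]hepta-1,5-dien-3-yl (2Z)-2-methylbut-2-enoate | C=C([C@H](CC=C(C)C)OC(=O)/C(C)=C\C)[C@@H]1CC=C(C)C(=O)C1 | intermediate
11 | (2S)-1-[(2R)-3,3-dimethyloxiran-2-yl]-3-[(1R)-4-methyl-5-oxocyclohex-3-en-1-yl]but-3-en-2-yl (2Z)-2-methylbut-2-enoate | C=C([C@H](C[C@H]1OC1(C)C)OC(=O)/C(C)=C\C)[C@@H]1CC=C(C)C(=O)C1 | intermediate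
12 | (2R)-2-methylbutanoic acid | CC[C@@H](C)C(=O)O | starting material
13 | (2R)-2-methylbutaneperoxoic acid | CC[C@@H](C)C(=O)OO | intermediate
14 | bis[(2R)-2-methylbutanoyl] peroxide | CC[C@@H](C)C(=O)OOC(=O)[C@H](C)CC | intermediate
15 | (1R,6S)-6-[(3S)-4-[(2R)-3,3-dimethyloxiran-2-yl]-3-{[(2Z)-2-methylbut-2-enoyl]oxy}but-1-en-2-yl]-3-methyl-2-oxocyclohex-3-en-1-yl (2R)-2-methylbutanoate (acyloxy cis to the side chain) | C=C([C@H](C[C@H]1OC1(C)C)OC(=O)/C(C)=C\C)[C@@H]1CC=C(C)C(=O)[C@@H]1OC(=O)[C@H](C)CC | intermediate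
16 | (1R,2S,6S)-6-[(3S)-4-[(2R)-3,3-dimethyloxiran-2-yl]-3-{[(2Z)-2-methylbut-2-enoyl]oxy}but-1-en-2-yl]-2-hydroxy-3-methylcyclohex-3-en-1-yl (2R)-2-methylbutanoate (OH, ester and side chain all cis) | C=C([C@H](C[C@H]1OC1(C)C)OC(=O)/C(C)=C\C)[C@@H]1CC=C(C)[C@H](O)[C@@H]1OC(=O)[C@H](C)CC | intermediate
17 | (1R,2R,3R,4S,6S)-4-[(3S)-4-[(2R)-3,3-dimethyloxiran-2-yl]-3-{[(2Z)-2-methylbut-2-enoyl]oxy}but-1-en-2-yl]-2-hydroxy-1-methyl-7-oxabicyclo[4.1.0]heptan-3-yl (2R)-2-methylbutanoate | C=C([C@H](C[C@H]1OC1(C)C)OC(=O)/C(C)=C\C)[C@@H]1C[C@@H]2O[C@]2(C)[C@H](O)[C@@H]1OC(=O)[C@H](C)CC | target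

## Step count and risks

Total: 9 steps (8 in the main line plus 1 reagent preparation, step 6). Longest linear sequence: 8 steps (1–5, 7–9) from (R)-carvone.

The three steps most likely to fail:

Step 1 (allylic oxidation of carvone). SeO2 can also abstract the tertiary allylic C6–H, which gives a tertiary alcohol, and the yield of the alcohol/enal pair is usually modest. The 2-substituted acrolein 3 is also prone to oligomerise. The fallback sets out from 1 and comes back at 3. Ene-type allylic chlorination of 1 with Ca(OCl)2 and solid CO2 in CH2Cl2/H2O gives (5R)-5-(3-chloroprop-1-en-2-yl)-2-methylcyclohex-2-en-1-one F1. Amine N-oxide oxidation of this allylic chloride (N-methylmorpholine N-oxide, KI cat., MeCN, 50 °C) then gives enal 3.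

Step 4 (angeloylation). The alcohol is a hindered secondary allylic one, and any nucleophilic activation of the angeloyl group risks Z-to-E isomerisation to the tiglate. The fallback sets out from 8 and comes back at 10, and it builds the Z-enoate on the ester instead of transferring it. Acylation of 8 with 2-[bis(2,2,2-trifluoroethoxy)phosphoryl]propanoic acid (N,N'-dicyclohexylcarbodiimide, DMAP cat., CH2Cl2) gives (3S)-6-methyl-2-[(1R)-4-methyl-5-oxocyclohex-3-en-1-yl]hepta-1,5-dien-3-yl 2-[bis(2,2,2-trifluoroethoxy)phosphoryl]propanoate F2. Still–Gennari olefination with acetaldehyde (KN(SiMe3)2, 18-crown-6, THF, −78 °C) then gives the Z-enoate 10.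

Step 7 (the proposed new step). Possible failures are reaction through the linear dienamine at C5, incomplete override of the substrate's trans preference, oxidation of the amine catalyst by the peroxide, and epimerisation of the kinetic cis product. The fallback uses known chemistry, sets out from 11 and comes back at 15. LiN(SiMe3)2 in THF at −78 °C followed by 2-(phenylsulfonyl)-3-phenyloxaziridine hydroxylates the α'-enolate anti to the C6 substituent. This gives the trans α'-hydroxy enone (2S)-1-[(2R)-3,3-dimethyloxiran-2-yl]-3-[(1S,2S)-2-hydroxy-4-methyl-3-oxocyclohex-4-en-1-yl]but-3-en-2-yl (2Z)-2-methylbut-2-enoate F3. Mitsunobu esterification with acid 12 (PPh3, DIAD, toluene, 0 °C) inverts C1 and gives 15. Step 6 is then not needed, so the total stays at 9 steps.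

## Further compounds

F1 | step 1 | (5R)-5-(3-chloroprop-1-en-2-yl)-2-methylcyclohex-2-en-1-one | C=C(CCl)[C@@H]1CC=C(C)C(=O)C1
F2 | step 4 | (3S)-6-methyl-2-[(1R)-4-methyl-5-oxocyclohex-3-en-1-yl]hepta-1,5-dien-3-yl 2-[bis(2,2,2-trifluoroethoxy)phosphoryl]propanoate (both epimers at the phosphonate-bearing carbon) | C=C([C@H](CC=C(C)C)OC(=O)C(C)P(=O)(OCC(F)(F)F)OCC(F)(F)F)[C@@H]1CC=C(C)C(=O)C1
F3 | step 7 | (2S)-1-[(2R)-3,3-dimethyloxiran-2-yl]-3-[(1S,2S)-2-hydroxy-4-methyl-3-oxocyclohex-4-en-1-yl]but-3-en-2-yl (2Z)-2-methylbut-2-enoate | C=C([C@H](C[C@H]1OC1(C)C)OC(=O)/C(C)=C\C)[C@@H]1CC=C(C)C(=O)[C@H]1O
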